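Everything rests on opening pyranone ring C at O1–C8a, C4–C4a and O1–C2, which leads back to 3,5-dimethoxybenzyne and a side-chain dec-2-ynoic acid. The key step exploits the adjacent C8a–O1 and C4a–C4 bonds on ring A, with the C5 methoxy flanking C4a and the other methoxy at C7: in one operation the carboxylate adds to the aryne through oxygen, the acyl group shifts to the neighbouring carbon and the phenoxide closes ring C. The precursors are an ortho-silylaryl triflate and a MOM-protected (S)-β-hydroxy ester ending in the ynoic acid; a Noyori hydrogenation sets the stereocentre.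

Key step: step 8

Remark on the chemistry: the alkyne is assumed to need a C-trimethylsilyl cap from step 3 to step 7, because a free terminal alkyne is a liability under ruthenium hydride catalysis and the methyl ester rules out acetylide formation with strong base; the silyl group then serves as the handle for carboxylation.

Step 1
Reactants: 1 3,5-dimethoxyphenol
Product: 2 2-bromo-3,5-dimethoxyphenol
Conditions: NBS (1.0 equiv), CH2Cl2, −78 °C → rt
Reagents that add atoms: N-bromosuccinimide, O=C1CCC(=O)N1Br
Why: Electrophilic aromatic bromination of a phenol, in which the hydroxyl group should steer bromine to its ortho position (C2, also para to a methoxy group) in a non-polar solvent at low temperature, the alternative C4 site being crowded between two methoxy groups; one equivalent of NBS limits double bromination and the hydrogen-bonded ortho isomer should be the less polar, separable product.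

Step 2
Reactants: 2 2-bromo-3,5-dimethoxyphenol
Product: 5 3,5-dimethoxy-2-(trimethylsilyl)phenyl trifluoromethanesulfonate, via aryl silyl ether 3 (not isolated), via lithium silylphenoxide 4 (not isolated)
Conditions: HMDS, THF, 70 °C; concentrate; n-BuLi, THF, −100 °C; Tf2O, −100 °C → rt
Reagents that add atoms: hexamethyldisilazane, C[Si](C)(C)N[Si](C)(C)C; trifluoromethanesulfonic anhydride, O=S(=O)(OS(=O)(=O)C(F)(F)F)C(F)(F)F
Why: O-silylation, bromine–lithium exchange and anionic 1,3-silyl shift from oxygen to carbon (retro-Brook rearrangement) should give the ortho-silyl phenoxide, which Tf2O traps at oxygen, the standard passage from ortho-bromophenols to ortho-silylaryl triflates.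

Step 3
Reactants: 6 hept-6-ynoic acid
Product: 9 7-(trimethylsilyl)hept-6-ynoic acid, via dilithio salt 7 (not isolated), via bis-silyl ester 8 (not isolated)
Conditions: LDA (2.2 equiv), THF, −78 °C; TMSCl (2.5 equiv), −78 °C → rt; 1 M HCl (work-up)
Reagents that add atoms: chlorotrimethylsilane, C[Si](C)(C)Cl
Why: Double deprotonation (carboxylate and acetylide) and silylation at both sites, followed by hydrolysis of the labile silyl ester on acidic work-up, is the routine C-silylation of a terminal alkynoic acid.

Step 4
Reactants: 9 7-(trimethylsilyl)hept-6-ynoic acid; 10 Meldrum's acid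
Product: 12 methyl 3-oxo-9-(trimethylsilyl)non-8-ynoate, via acyl Meldrum's acid 11 (not isolated)
Conditions: DCC, DMAP, CH2Cl2, 0 °C → rt; filter; MeOH, 65 °C
Reagents that add atoms: methanol, CO
Why: Carbodiimide-mediated C-acylation of Meldrum's acid followed by methanolysis with loss of acetone and CO2 is the standard two-carbon homologation of an acid to a β-keto ester, and its near-neutral conditions should leave the silylalkyne untouched.

Step 5
Reactants: 12 methyl 3-oxo-9-(trimethylsilyl)non-8-ynoate
Product: 13 methyl (S)-3-hydroxy-9-(trimethylsilyl)non-8-ynoate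
Conditions: RuCl2[(S)-BINAP] (1 mol %), H2 (4 atm), MeOH, 50 °C
Reagents that add atoms: none
Why: Noyori asymmetric hydrogenation, in which the β-keto ester chelates ruthenium through both carbonyl oxygens and the (S)-BINAP ligand directs hydride to the ketone face that gives the (S)-carbinol (the sense known for simple 3-oxoalkanoates), while the remote, shielded silylalkyne cannot chelate and should not be reduced at this pressure.

Step 6
Reactants: 13 methyl (S)-3-hydroxy-9-(trimethylsilyl)non-8-ynoate
Product: 14 methyl (S)-3-(methoxymethoxy)-9-(trimethylsilyl)non-8-ynoate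
Conditions: MOMCl, iPr2NEt, CH2Cl2, 0 °C → rt
Reagents that add atoms: chloromethyl methyl ether, COCCl
Why: O-alkylation of the secondary alcohol with an α-chloro ether under mild amine base (acetal protection) breaks no bond at the stereocentre, and the MOM ether is chosen because it is inert to fluoride and base in steps 7 and 8.

Step 7
Reactants: 14 methyl (S)-3-(methoxymethoxy)-9-(trimethylsilyl)non-8-ynoate
Product: 16 (S)-10-methoxy-8-(methoxymethoxy)-10-oxodec-2-ynoic acid, via cesium alkynoate 15 (not isolated)
Conditions: CsF (2 equiv), CO2 (1 atm), DMSO, rt; then cold 1 M HCl to pH 3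
Reagents that add atoms: carbon dioxide, O=C=O
Why: Fluoride-mediated desilylative carboxylation of an alkynylsilane, in which fluoride attacks silicon and the alkynyl group is passed to CO2 as it is released, should form the alkynoate without any strong base, so the methyl ester and its α-protons are not engaged.

Step 8
Reactants: 5 3,5-dimethoxy-2-(trimethylsilyl)phenyl trifluoromethanesulfonate; 16 (S)-10-methoxy-8-(methoxymethoxy)-10-oxodec-2-ynoic acid
Product: 19 methyl (S)-7-(5,7-dimethoxy-4-oxo-4H-chromen-2-yl)-3-(methoxymethoxy)heptanoate, via 3,5-dimethoxybenzyne 17 (not isolated), via hydroxyaryl ynone 18 (not isolated)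
Conditions: 5 (1.5 equiv), CsF (4 equiv), THF, 125 °C, sealed tube
Reagents that add atoms: none
Why: CsF strips the silyl group from 5 with loss of triflate and so unmasks aryne 17; the carboxylate of 16 bonds through oxygen to the aryne carbon that is meta to both methoxy groups (the future C8a), the aryl anion left on the carbon ortho to a methoxy group (the future C4a) adds to the carbonyl of its own ester, and collapse of the strained four-membered adduct moves the acyl group from oxygen to carbon to leave the phenoxide of ynone 18. The closest known reaction type is the fluoride-induced aryne insertion into the C(O)–O bond of carboxylic acids, which gives ortho-hydroxyaryl ketones and, from arylpropiolic acids, flavones in the same flask; an alkyl-substituted alk-2-ynoic acid is a further substrate of this class. Ring C then closes by 6-endo-dig oxa-Michael addition of the phenoxide oxygen to the β-carbon of the ynone (O1–C2), the only electrophilic alkyne carbon, so the 5-exo mode is not expected. No stereocentre is formed, and the side-chain carbinol centre, masked as its MOM ether, takes no part. The step needs a single orientation of addition to the unsymmetrical aryne; the methoxy group next to the triple bond secures it by distorting the aryne and by inductively stabilising negative charge on the carbon it flanks, which sends the oxygen nucleophile to the far carbon and places the carbonyl beside the C5 methoxy with the second methoxy at C7. Heating in a sealed tube is chosen so that acyl migration outruns protonation of the aryl anion, which would end at a simple aryl ester.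

Step 9
Reactants: 19 methyl (S)-7-(5,7-dimethoxy-4-oxo-4H-chromen-2-yl)-3-(methoxymethoxy)heptanoate
Product: 20 Penithochromone Q, methyl (S)-7-(5,7-dimethoxy-4-oxo-4H-chromen-2-yl)-3-hydroxyheptanoate
Conditions: HCl (3 M in MeOH), MeOH, 0 → 40 °C
Reagents that add atoms: none
Why: Acid-catalysed acetal exchange (methanolysis of the MOM ether) should free the secondary alcohol, methanol as solvent makes any ester exchange degenerate, and the chromone and the carbinol centre are stable to dilute acid at this temperature.

Compound list
1 | 3,5-dimethoxyphenol | COc1cc(O)cc(OC)c1 | starting material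
2 | 2-bromo-3,5-dimethoxyphenol | COc1cc(O)c(Br)c(OC)c1 | intermediate
3 | (2-bromo-3,5-dimethoxyphenoxy)trimethylsilane | COc1cc(O[Si](C)(C)C)c(Br)c(OC)c1 | intermediate (not isolated)
4 | lithium 3,5-dimethoxy-2-(trimethylsilyl)phenoxide | [Li+].[O-]c1cc(OC)cc(OC)c1[Si](C)(C)C | intermediate (not isolated)
5 | 3,5-dimethoxy-2-(trimethylsilyl)phenyl trifluoromethanesulfonate | COc1cc(OC)c([Si](C)(C)C)c(OS(=O)(=O)C(F)(F)F)c1 | intermediate
6 | hept-6-ynoic acid | C#CCCCCC(=O)O | starting material
7 | lithium 7-lithiohept-6-ynoate | [Li+].[Li+].[C-]#CCCCCC(=O)[O-] | intermediate (not isolated)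
8 | trimethylsilyl 7-(trimethylsilyl)hept-6-ynoate | C[Si](C)(C)C#CCCCCC(=O)O[Si](C)(C)C | intermediate (not isolated)
9 | 7-(trimethylsilyl)hept-6-ynoic acid | C[Si](C)(C)C#CCCCCC(=O)O | intermediate
10 | Meldrum's acid (2,2-dimethyl-1,3-dioxane-4,6-dione) | CC1(C)OC(=O)CC(=O)O1 | starting material
11 | 5-[1-hydroxy-7-(trimethylsilyl)hept-6-yn-1-ylidene]-2,2-dimethyl-1,3-dioxane-4,6-dione | CC1(C)OC(=O)C(=C(O)CCCCC#C[Si](C)(C)C)C(=O)O1 | intermediate (not isolated)
12 | methyl 3-oxo-9-(trimethylsilyl)non-8-ynoate | COC(=O)CC(=O)CCCCC#C[Si](C)(C)C | intermediate
13 | methyl (S)-3-hydroxy-9-(trimethylsilyl)non-8-ynoate | COC(=O)C[C@@H](O)CCCCC#C[Si](C)(C)C | intermediate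
14 | methyl (S)-3-(methoxymethoxy)-9-(trimethylsilyl)non-8-ynoate | COC(=O)C[C@@H](OCOC)CCCCC#C[Si](C)(C)C | intermediate
15 | cesium (S)-10-methoxy-8-(methoxymethoxy)-10-oxodec-2-ynoate | [Cs+].COC(=O)C[C@@H](OCOC)CCCCC#CC(=O)[O-] | intermediate (not isolated)
16 | (S)-10-methoxy-8-(methoxymethoxy)-10-oxodec-2-ynoic acid | COC(=O)C[C@@H](OCOC)CCCCC#CC(=O)O | intermediate
17 | 3,5-dimethoxybenzyne (1,2-didehydro-3,5-dimethoxybenzene) | COC1=CC(OC)=CC#C1 | intermediate (not isolated)
18 | methyl (S)-10-(2-hydroxy-4,6-dimethoxyphenyl)-3-(methoxymethoxy)-10-oxodec-8-ynoate (formed as its phenoxide) | COC(=O)C[C@@H](OCOC)CCCCC#CC(=O)c1c(O)cc(OC)cc1OC | intermediate (not isolated)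
19 | methyl (S)-7-(5,7-dimethoxy-4-oxo-4H-chromen-2-yl)-3-(methoxymethoxy)heptanoate | COC(=O)C[C@@H](OCOC)CCCCc1cc(=O)c2c(OC)cc(OC)cc2o1 | intermediate
20 | Penithochromone Q, methyl (S)-7-(5,7-dimethoxy-4-oxo-4H-chromen-2-yl)-3-hydroxyheptanoate | COC(=O)C[C@@H](O)CCCCc1cc(=O)c2c(OC)cc(OC)cc2o1 | target

Total step count: 9 (steps 1–2 make the aryne precursor, steps 3–7 the alkynoic acid, steps 8–9 join the two and finish).
Longest linear sequence: 7 steps (steps 3–9, from hept-6-ynoic acid).

Steps most likely to fail

Step 8. The aryl anion formed after O-arylation may be quenched by proton transfer before it migrates the acyl group, so that the sequence stops at an aryl ester, or the alkynoate may lose CO2 on heating with fluoride. The fallback sets out from 1 and 16 and comes back at 19. Phenol 1 is iodinated ortho to the hydroxyl group (NIS, CH2Cl2, −78 °C → rt) to 2-iodo-3,5-dimethoxyphenol F1. F1 and acid 16 are then joined under CO in a palladium-catalysed decarboxylative carbonylative alkynylation (PdCl2(PPh3)2, 1,4-bis(diphenylphosphino)butane, Et3N, CO 10 atm, DMSO, 80 °C). In this coupling the aroyl–palladium species formed from F1 and CO takes up the alkynyl group that 16 releases with loss of CO2, which should give ynone 18; addition of Et2NH closes it to 19. Ring C is then assembled from an aryl iodide, CO and the alkyne, with no aryne involved.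

Step 7. The alkynyl species released by fluoride may pick up a proton faster than it captures CO2, or the basic medium may start β-elimination of the MOM-oxy group next to the ester. The fallback sets out from 14 and comes back at 16. The silyl group is removed on purpose (K2CO3, MeOH, rt) to give methyl (S)-3-(methoxymethoxy)non-8-ynoate F2. Its alkyne C–H bond is then carboxylated catalytically through a silver acetylide (AgI 2 mol %, Cs2CO3, CO2 2 atm, DMF, 50 °C; cold dilute HCl), again without a stoichiometric strong base.

Step 1. Site selectivity may be poor, with bromination para to the hydroxyl group (between the two methoxy groups) or double bromination. The fallback sets out from 1 and comes back at 5, bypassing 2 to 4; it fixes the position of silicon by directed ortho-metalation instead of electrophilic substitution. Phenol 1 is carbamoylated (ClCONEt2, K2CO3, MeCN, 80 °C) to 3,5-dimethoxyphenyl diethylcarbamate F3. Lithiation at the position flanked by the carbamate and a methoxy group (s-BuLi, TMEDA, THF, −78 °C) and quenching with TMSCl should give 3,5-dimethoxy-2-(trimethylsilyl)phenyl diethylcarbamate F4. Reductive cleavage of the carbamate (LiAlH4, THF, 0 °C → rt) frees 3,5-dimethoxy-2-(trimethylsilyl)phenol F5, which is triflated (Tf2O, pyridine, CH2Cl2, 0 °C) to 5.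

Further compounds
F1 | step 8 | 2-iodo-3,5-dimethoxyphenol | COc1cc(O)c(I)c(OC)c1
F2 | step 7 | methyl (S)-3-(methoxymethoxy)non-8-ynoate | COC(=O)C[C@@H](OCOC)CCCCC#C
F3 | step 1 | 3,5-dimethoxyphenyl diethylcarbamate | CCN(CC)C(=O)Oc1cc(OC)cc(OC)c1
F4 | step 1 | 3,5-dimethoxy-2-(trimethylsilyl)phenyl diethylcarbamate | CCN(CC)C(=O)Oc1cc(OC)cc(OC)c1[Si](C)(C)C
F5 | step 1 | 3,5-dimethoxy-2-(trimethylsilyl)phenol | COc1cc(O)c([Si](C)(C)C)c(OC)c1
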